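Start from the list.

    Z + G ⇌ G + D (K1 = 1.5, k1 = 190 M⁻¹ s⁻¹, Ea1 = 59.0 kJ mol⁻¹, ΔH1 = 4.00 kJ mol⁻¹)
    Q + G + D → G + L (k2 = 33000 M⁻² s⁻¹, Ea2 = 12.0 kJ mol⁻¹)
    X ⇌ Q, rate k3*(cs3 - [Q]) while solid is left; crystals form when [Q] > cs3 (cs3 = 2.5 mM, k3 = 0.045 s⁻¹)
    Q + L → Q.L (k4 = 0.0025 M⁻¹ s⁻¹, Ea4 = 75.0 kJ mol⁻¹)
    (constants at 90 °C)

| flask | Z | X | G | temperature | time |
|---|---|---|---|---|---|
| amber | 30 mM (fed, over 40 min) | 31.5 mM | 15 µM | 65 °C | 80 min |
| green | 30 mM (fed, over 40 min) | 31.5 mM | 15 µM | 115 °C | 80 min |
| ochre | 30 mM (fed, over 40 min) | 31.5 mM | 15 µM | 90 °C | 80 min |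

- solid, in amounts per volume of the solution: X
- all constants are for 90 °C and move with temperature by the activation energies and enthalpies
- at the start none of X is in solution

1. the flask that comes out highest in amount of D, in percent of the Z charged, or "all alike" when all lie within 1.5 percentage points (amber / green / ochre / all alike)
2. D at the end, in percent of the Z charged, amber
3. D at the end, in percent of the Z charged, green
4. D at the end, in percent of the Z charged, ochre

1. The rule of thumb, tried on ochre, whose constants stand as given: call step one a fast equilibrium, so that D/Z equals K, which is 1.5.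

2. Take Q at its solubility while solid X lasts, which makes step two pseudo-first-order in D, with a rate constant c of 0.0742 min⁻¹. A dissolving flow equal to the feed holds Q 11.1% under that solubility, a small correction.

3. Now find the border. G carries both the way back from D and the way on, so it cancels from their ratio. Call x the rate onward over the rate back: x = k2·cs3·K/k1 = 0.651. The rule of thumb needs x far below 1, and here it is not.

4. So correct it. Suppose that after the feed Z and D fall together at one fractional rate. Setting their two fractional rates equal gives: ρ squared, plus (one plus x minus K) times ρ, equals K. This yields 1.15, the standing ratio ρ: D over Z once both fall together. It lies below K.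

5. The pool Z + D drains through its D share, ρ/(one plus ρ), which is 53.5%, so the pool falls at 0.0397 min⁻¹. If the same rate and share hold during the feed of 40 min, the pool builds to 50.1% of the charge. After the remaining 40.0 min, my reckoning puts D in ochre at 5.47% of the charge. Q under its solubility slows the drain, so I read this as low.

6. The forecast expects that “the coolest flask keeps the most D” and gives amber as highest, with amber 14.8%, green 3.6% and ochre 7.1%.

7. The simulation puts amber highest, with amber 14.4%, green 3.50% and ochre 6.92%, so ochre lies above my 5.47%. Ochre ends with Z at 6.0% of the charge and X at 8.15% of its own, a D/Z of 1.16 against ρ of 1.15. In green at 34.2 min, D falls back 4.2 times faster than it goes on, and with K of 1.63 that makes ρ 1.49. A neighbour of green with 0.0090 mM of G ends with solid X at 7.21% of its own, Q at 2.42 mM, D at 9.63% and Z at 6.50%, a D/Z of 1.48.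

The numbers of this flask come from no measurement; the rest is arithmetic.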